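I had to choose L. The next flask takes E at 0.20 M, and the choice was whether to keep L at 5.0 mM, judged by how G stood against D.

| flask | E | L | remark | time |
|---|---|---|---|---|
| blue | 0.10 M | 5 mM | run made earlier |  |
| amber | 0.15 M | 5 mM | run made earlier |  |
| red | 0.20 M | 10 mM | run made earlier |  |
| flask | 0.20 M | 5.0 mM |  | 5.0 h |

- blue (time / h: G / %, D / %): 1.33: 26, 14; 2.50: 7, 11; 4.00: 3, 7; 5.00: 0, 6; 6.00: 0, 7
- amber (time / h: G / %, D / %): 0.500: 41, 10; 1.50: 19, 12; 3.00: 5, 10; 4.00: 2, 9; 6.00: 1, 6
- red (time / h: G / %, D / %): 1.33: 20, 11; 2.50: 10, 11; 4.00: 0, 5; 5.00: 0, 6; 6.00: 1, 5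

(readings scatter by 1.5 percentage points)



* ratio of G to D at 1.0 min
* ratio of G to D at 5.0 h
* which of G and D there is more of at 5.0 h

I divided the rate of making G by the rate of making D, so that time dropped out. I assumed that both steps go with c_E times c_L, so c_E and c_L cancel as well. The amber run's earliest reading gave G 41% and D 10% at 0.500 h, a ratio of 4.10. But G was already being lost: amber G fell to 19% by 1.50 h, a net loss of 0.769 /h as read. I took G made in that first interval to have stood for 0.250 h on average, so I raised the ratio to 4.97. This is my estimate of the split, G made per D made, a selectivity factor. Under my assumption c_L cancels in it, so changing L promised no better split, and I kept 5.0 mM. I expected about 4.97 at 1.0 min. The blue run read G 0% and D 6% at 5.00 h, so I expected D ahead in the flask at 5.0 h.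

The forecast gave 4.5 at 1.0 min, 0.13 at 5.0 h and D ahead, holding that “the split looks parallel”. Its early ratio stood lower than my 4.97.

The flask gave 5.41 at 1.0 min and 0.160 at 5.0 h, with G 1.32% and D 8.22%, so D led.

    E + L ⇌ D + L, rate k1*[E]*[L] forward; the back reaction follows from the equilibrium constant (K = 2.10, k = 1.27 /M/min)
    G → Q (k = 0.0228 /min)
    E + L ⇌ G + L, rate k3*[E]*[L] forward; the back reaction follows from the equilibrium constant (K = 21.0, k = 6.95 /M/min)

Both forward steps out of E carry c_E times c_L, and I carried the split unchanged to a neighbour flask charged with 1.30 mM of L, where it again said about 4.97 at 1.0 min. That neighbour flask gave 5.41, equal to the flask's 5.41. At 5.0 h the neighbour flask held G 3.30% and D 12.9%, a ratio of 0.256, with 5.2% of its E left.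

(All runs stem from a simulated flask with constants of no real substance; noise was put on by code.)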